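**Retrosynthetic overview**
Locants: lignan numbering, unprimed = guaiacyl half, primed = prenyloxyaryl half. The target is (7S,8S,7'R,8'S): cis-fused, guaiacyl endo on ring A (C7–O–C9'–C8'–C8), prenyloxyaryl exo on ring B (C7'–O–C9–C8–C8').
Late stage: desilylation ⇐ prenylation ⇐ debenzylation; the ring B ether ⇐ lactone (C9 carried as C=O) by reduction and re-closure without touching C7'.
C7–H and C8–H ⇐ convex-face hydrogenation of a C7=C8 enol ether (ring A as a 2-aryl-4,5-dihydrofuran); this is what places the guaiacyl group endo.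
Key disconnection: the ring-fusion bond C8–C8', made by intramolecular carbene cyclopropanation of an (R)-1-arylallyl 2-diazo-3-aryl-3-oxopropanoate (lactone ring B closes first), then in the same pot an iodide-induced Cloke–Wilson rearrangement (ring A closes second). Enabling feature: C8 lies between the O-bearing carbons C7 (aryl) and C9, so with C7 as ketone and C9 as ester carbonyl it is a diazo-stabilised carbene carbon, while C8'–C9' is a vinyl group on the C7' carbinol that the C9 ester ties to C8.
Precursor ⇐ lipase-resolved (R)-allylic acetate + aroyl imidazole (crossed Claisen condensation) + diazo transfer; only C7' is preset.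

Key step: step 7

Assumption: the lipase is taken to acylate the (R)-enantiomer of the 1-arylallyl alcohol (aryl as the large, vinyl as the medium substituent), as it does with simple 1-arylalkanols.

**Step 1**
Reactants: 1 4-(benzyloxy)-3-methoxybenzaldehyde; 2 vinylmagnesium bromide
Product: 3 rac-1-[4-(benzyloxy)-3-methoxyphenyl]prop-2-en-1-ol
Conditions: CH2=CHMgBr (1.2 equiv), THF, 0 °C; aq. NH4Cl
Reagents that add atoms: vinylmagnesium bromide (2), C=C[Mg]Br
Why: Grignard 1,2-addition to the aryl aldehyde should give the racemic secondary allylic alcohol, whose stereocenter (the future C7') is formed without control and is resolved in step 2.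

**Step 2**
Reactants: 3 rac-1-[4-(benzyloxy)-3-methoxyphenyl]prop-2-en-1-ol; 4 vinyl acetate
Product: 5 (R)-1-[4-(benzyloxy)-3-methoxyphenyl]prop-2-en-1-yl acetate
Conditions: Novozym 435 (immobilised lipase B from Candida antarctica), vinyl acetate (3 equiv), MTBE, 30 °C, run to about half conversion; chromatography on Et3N-deactivated silica
Reagents that add atoms: vinyl acetate (4), CC(=O)OC=C
Why: Lipase-catalysed kinetic resolution by irreversible transesterification should acylate only the (R)-alcohol, which fixes C7' as R and at the same time installs the acetyl group whose two carbons become C8 and C9.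

**Step 3**
Reactants: 6 vanillic acid; 7 chlorotriisopropylsilane
Product: 9 3-methoxy-4-(triisopropylsilyloxy)benzoic acid, via bis-silylated benzoate 8 (not isolated)
Conditions: i-Pr3SiCl (2.3 equiv), imidazole (5 equiv), DMF, rt; then AcOH/THF/H2O, rt
Reagents that add atoms: chlorotriisopropylsilane (7), CC(C)[Si](Cl)(C(C)C)C(C)C
Why: Silylation of both the phenol and the acid followed by selective hydrolysis of the labile silyl ester should leave the robust aryl silyl ether, the phenol protecting group that lasts until the final step.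

**Step 4**
Reactants: 9 3-methoxy-4-(triisopropylsilyloxy)benzoic acid; 10 1,1'-carbonyldiimidazole
Product: 11 1-[3-methoxy-4-(triisopropylsilyloxy)benzoyl]imidazole
Conditions: carbonyldiimidazole (1.1 equiv), CH2Cl2, rt; quick cold-water wash, used crude
Reagents that add atoms: 1,1'-carbonyldiimidazole (10), O=C(n1ccnc1)n1ccnc1
Why: Acid activation with carbonyldiimidazole should give the acyl imidazole, an acyl donor that reacts cleanly with carbon nucleophiles.

**Step 5**
Reactants: 5 (R)-1-[4-(benzyloxy)-3-methoxyphenyl]prop-2-en-1-yl acetate; 11 1-[3-methoxy-4-(triisopropylsilyloxy)benzoyl]imidazole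
Product: 12 (R)-1-[4-(benzyloxy)-3-methoxyphenyl]prop-2-en-1-yl 3-[3-methoxy-4-(triisopropylsilyloxy)phenyl]-3-oxopropanoate
Conditions: LiN(SiMe3)2 (2.2 equiv), THF, −78 °C; then 11 (1.05 equiv), −78 → −40 °C; aq. NH4Cl
Reagents that add atoms: none
Why: In this crossed Claisen condensation the lithium enolate of acetate 5 should be C-acylated by 11 while the second equivalent of base stores the product as its enolate and so prevents double acylation; no bond to C7' is made or broken.

**Step 6**
Reactants: 12 the 3-oxopropanoate from step 5; 13 4-acetamidobenzenesulfonyl azide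
Product: 14 (R)-1-[4-(benzyloxy)-3-methoxyphenyl]prop-2-en-1-yl 2-diazo-3-[3-methoxy-4-(triisopropylsilyloxy)phenyl]-3-oxopropanoate
Conditions: 4-acetamidobenzenesulfonyl azide (1.2 equiv), Et3N (2 equiv), MeCN, 0 °C → rt
Reagents that add atoms: 4-acetamidobenzenesulfonyl azide (13), CC(=O)Nc1ccc(S(=O)(=O)N=[N+]=[N-])cc1
Why: Regitz diazo transfer to the active methylene group of the 1,3-dicarbonyl compound should place the carbene precursor on C8.

**Step 7**
Reactants: 14 the 2-diazo-3-oxopropanoate from step 6
Product: 16 (3R,3aS)-3-[4-(benzyloxy)-3-methoxyphenyl]-6-[3-methoxy-4-(triisopropylsilyloxy)phenyl]-3a,4-dihydro-1H,3H-furo[3,4-c]furan-1-one, via cyclopropane lactone 15 (not isolated)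
Conditions: Rh2(OAc)4 (1 mol %), 1,2-dichloroethane, 60 °C, slow addition of 14; then n-Bu4NI (0.2 equiv), 80 °C, same pot
Reagents that add atoms: none
Why: Rh2(OAc)4 converts the diazo group into an electrophilic rhodium carbenoid at C8 that adds to the pendant vinyl group, making C8–C8' and C8–C9' (cyclopropane 15); iodide then opens this ketone- and lactone-activated cyclopropane by SN2 attack at its CH2 carbon C9', and the aroyl enolate set free displaces iodide with its ketone oxygen to give enol ether 16. The closest known reaction types are the intramolecular cyclopropanation of allylic 2-diazo-3-oxo esters to 1-acyl-3-oxabicyclo[3.1.0]hexan-2-ones and the nucleophile-catalysed Cloke–Wilson rearrangement of 1-acylcyclopropane-1-carboxylates to 4,5-dihydrofuran-3-carboxylates. Ring B closes as the γ-lactone by the C8–C8' bond (carbene attack on the internal alkene carbon, a 5-exo mode with respect to the ester tether), and ring A closes by 5-exo-tet O-alkylation at C9'. The only new stereocenter that survives, C8', is controlled by the C7' center: in the carbene addition the aryl group at C7' should take the exo position, anti to the cyclopropane CH2, which makes aryl and C9' trans on ring B, while the C8 center of 15 is lost again when C8 becomes sp2. The step needs chemoselectivity for cyclopropanation over aromatic cycloaddition, C–H insertion and ionisation of the allylic ester, which the carboxylate-ligated dirhodium catalyst, the five-membered transition state and slow addition at moderate temperature should secure; it also needs O- over C-alkylation in the second stage, which is secured because C-alkylation only regenerates 15 while O-alkylation releases the strain of the bicyclo[3.1.0]hexane.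

**Step 8**
Reactants: 16 the enol ether lactone from step 7
Product: 17 (3R,3aS,6S,6aR)-3-[4-(benzyloxy)-3-methoxyphenyl]-6-[3-methoxy-4-(triisopropylsilyloxy)phenyl]tetrahydro-1H,3H-furo[3,4-c]furan-1-one
Conditions: H2 (4 atm), Pd/C (10 wt %), pyridine (0.5 equiv), EtOAc, rt
Reagents that add atoms: none
Why: Heterogeneous catalytic hydrogenation should add both hydrogens to the convex face of the bicycle (the face of C8'–H), so that C8–H is cis to C8'–H (cis ring fusion) and C7–H is cis to C8–H (silyloxyaryl group endo), while pyridine suppresses hydrogenolysis of the benzyl ether and of the benzylic C–O bonds.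

**Step 9**
Reactants: 17 the saturated lactone from step 8
Product: 18 (R)-[4-(benzyloxy)-3-methoxyphenyl]{(3S,4S,5S)-4-(hydroxymethyl)-5-[3-methoxy-4-(triisopropylsilyloxy)phenyl]tetrahydrofuran-3-yl}methanol
Conditions: LiBH4 (2 equiv), THF, 0 °C → rt
Reagents that add atoms: none
Why: Hydride reduction of the lactone should give the 1,4-diol and leave the ethers, the aryl silyl ether and all four stereocenters untouched.

**Step 10**
Reactants: 18 the diol from step 9
Product: 20 (1S,3aS,4R,6aS)-4-[4-(benzyloxy)-3-methoxyphenyl]-1-[3-methoxy-4-(triisopropylsilyloxy)phenyl]tetrahydro-1H,3H-furo[3,4-c]furan, via primary mesylate 19 (not isolated)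
Conditions: MsCl (1.1 equiv), Et3N (3 equiv), CH2Cl2, 0 °C → rt
Reagents that add atoms: none
Why: Selective sulfonylation of the primary alcohol followed by intramolecular Williamson etherification (5-exo-tet) by the secondary benzylic hydroxyl should close ring B with retention at C7', because no bond to C7' is broken.

**Step 11**
Reactants: 20 the benzyl- and silyl-protected furofuran from step 10
Product: 21 4-[(1R,3aS,4S,6aS)-4-[3-methoxy-4-(triisopropylsilyloxy)phenyl]tetrahydro-1H,3H-furo[3,4-c]furan-1-yl]-2-methoxyphenol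
Conditions: H2 (1 atm), Pd/C (10 wt %), EtOAc, rt
Reagents that add atoms: none
Why: Hydrogenolysis of the aryl benzyl ether should free the phenol of the exo aryl group, the cyclic benzylic ethers being cleaved much more slowly under neutral conditions at low pressure.

**Step 12**
Reactants: 21 the monophenol from step 11; 22 1-bromo-3-methylbut-2-ene
Product: 23 (1S,3aS,4R,6aS)-1-[3-methoxy-4-(triisopropylsilyloxy)phenyl]-4-{3-methoxy-4-[(3-methylbut-2-en-1-yl)oxy]phenyl}tetrahydro-1H,3H-furo[3,4-c]furan
Conditions: prenyl bromide (1.2 equiv), K2CO3, acetone, rt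
Reagents that add atoms: 1-bromo-3-methylbut-2-ene (22), CC(C)=CCBr
Why: Williamson ether synthesis should prenylate only the free phenol of the exo aryl group, since the other phenol is still masked as its silyl ether.

**Step 13**
Reactants: 23 the prenyl ether from step 12
Product: 24 2-methoxy-4-[(1S,3aS,4R,6aS)-4-{3-methoxy-4-[(3-methylbut-2-en-1-yl)oxy]phenyl}tetrahydro-1H,3H-furo[3,4-c]furan-1-yl]phenol (target)
Conditions: n-Bu4NF (1.1 equiv), AcOH (1.1 equiv), THF, 0 °C
Reagents that add atoms: none
Why: Fluoride-induced cleavage of the aryl silyl ether, buffered with acetic acid so that no free phenoxide builds up, should release the target without touching the prenyl ether or the benzylic ether stereocenters.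

**Compound list**
1 | 4-(benzyloxy)-3-methoxybenzaldehyde | COc1cc(C=O)ccc1OCc1ccccc1 | starting material
2 | vinylmagnesium bromide | C=C[Mg]Br | starting material
3 | rac-1-[4-(benzyloxy)-3-methoxyphenyl]prop-2-en-1-ol | C=CC(O)c1ccc(OCc2ccccc2)c(OC)c1 | intermediate
4 | vinyl acetate | CC(=O)OC=C | starting material
5 | (R)-1-[4-(benzyloxy)-3-methoxyphenyl]prop-2-en-1-yl acetate | CC(=O)O[C@H](C=C)c1ccc(OCc2ccccc2)c(OC)c1 | intermediate
6 | vanillic acid | COc1cc(C(=O)O)ccc1O | starting material
7 | chlorotriisopropylsilane | CC(C)[Si](Cl)(C(C)C)C(C)C | starting material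
8 | triisopropylsilyl 3-methoxy-4-(triisopropylsilyloxy)benzoate | COc1cc(C(=O)O[Si](C(C)C)(C(C)C)C(C)C)ccc1O[Si](C(C)C)(C(C)C)C(C)C | intermediate
9 | 3-methoxy-4-(triisopropylsilyloxy)benzoic acid | COc1cc(C(=O)O)ccc1O[Si](C(C)C)(C(C)C)C(C)C | intermediate
10 | 1,1'-carbonyldiimidazole | O=C(n1ccnc1)n1ccnc1 | starting material
11 | 1-[3-methoxy-4-(triisopropylsilyloxy)benzoyl]imidazole | COc1cc(C(=O)n2ccnc2)ccc1O[Si](C(C)C)(C(C)C)C(C)C | intermediate
12 | (R)-1-[4-(benzyloxy)-3-methoxyphenyl]prop-2-en-1-yl 3-[3-methoxy-4-(triisopropylsilyloxy)phenyl]-3-oxopropanoate | COc1cc(C(=O)CC(=O)O[C@H](C=C)c2ccc(OCc3ccccc3)c(OC)c2)ccc1O[Si](C(C)C)(C(C)C)C(C)C | intermediate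
13 | 4-acetamidobenzenesulfonyl azide | CC(=O)Nc1ccc(S(=O)(=O)N=[N+]=[N-])cc1 | starting material
14 | (R)-1-[4-(benzyloxy)-3-methoxyphenyl]prop-2-en-1-yl 2-diazo-3-[3-methoxy-4-(triisopropylsilyloxy)phenyl]-3-oxopropanoate | COc1cc(C(=O)C(=[N+]=[N-])C(=O)O[C@H](C=C)c2ccc(OCc3ccccc3)c(OC)c2)ccc1O[Si](C(C)C)(C(C)C)C(C)C | intermediate
15 | (1S,4R,5R)-4-[4-(benzyloxy)-3-methoxyphenyl]-1-[3-methoxy-4-(triisopropylsilyloxy)benzoyl]-3-oxabicyclo[3.1.0]hexan-2-one (aryl anti to the cyclopropane CH2) | COc1cc(C(=O)[C@]23C[C@H]2[C@H](c2ccc(OCc4ccccc4)c(OC)c2)OC3=O)ccc1O[Si](C(C)C)(C(C)C)C(C)C | intermediate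
16 | (3R,3aS)-3-[4-(benzyloxy)-3-methoxyphenyl]-6-[3-methoxy-4-(triisopropylsilyloxy)phenyl]-3a,4-dihydro-1H,3H-furo[3,4-c]furan-1-one | COc1cc(C2=C3C(=O)O[C@@H](c4ccc(OCc5ccccc5)c(OC)c4)[C@@H]3CO2)ccc1O[Si](C(C)C)(C(C)C)C(C)C | intermediate
17 | (3R,3aS,6S,6aR)-3-[4-(benzyloxy)-3-methoxyphenyl]-6-[3-methoxy-4-(triisopropylsilyloxy)phenyl]tetrahydro-1H,3H-furo[3,4-c]furan-1-one | COc1cc([C@H]2OC[C@@H]3[C@H]2C(=O)O[C@H]3c2ccc(OCc4ccccc4)c(OC)c2)ccc1O[Si](C(C)C)(C(C)C)C(C)C | intermediate
18 | (R)-[4-(benzyloxy)-3-methoxyphenyl]{(3S,4S,5S)-4-(hydroxymethyl)-5-[3-methoxy-4-(triisopropylsilyloxy)phenyl]tetrahydrofuran-3-yl}methanol | COc1cc([C@H]2OC[C@@H]([C@@H](O)c3ccc(OCc4ccccc4)c(OC)c3)[C@H]2CO)ccc1O[Si](C(C)C)(C(C)C)C(C)C | intermediate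
19 | primary methanesulfonate of diol 18 | COc1cc([C@H]2OC[C@@H]([C@@H](O)c3ccc(OCc4ccccc4)c(OC)c3)[C@H]2COS(C)(=O)=O)ccc1O[Si](C(C)C)(C(C)C)C(C)C | intermediate
20 | (1S,3aS,4R,6aS)-4-[4-(benzyloxy)-3-methoxyphenyl]-1-[3-methoxy-4-(triisopropylsilyloxy)phenyl]tetrahydro-1H,3H-furo[3,4-c]furan | COc1cc([C@H]2OC[C@@H]3[C@H]2CO[C@H]3c2ccc(OCc4ccccc4)c(OC)c2)ccc1O[Si](C(C)C)(C(C)C)C(C)C | intermediate
21 | 4-[(1R,3aS,4S,6aS)-4-[3-methoxy-4-(triisopropylsilyloxy)phenyl]tetrahydro-1H,3H-furo[3,4-c]furan-1-yl]-2-methoxyphenol | COc1cc([C@H]2OC[C@@H]3[C@H]2CO[C@H]3c2ccc(O)c(OC)c2)ccc1O[Si](C(C)C)(C(C)C)C(C)C | intermediate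
22 | 1-bromo-3-methylbut-2-ene (prenyl bromide) | CC(C)=CCBr | starting material
23 | (1S,3aS,4R,6aS)-1-[3-methoxy-4-(triisopropylsilyloxy)phenyl]-4-{3-methoxy-4-[(3-methylbut-2-en-1-yl)oxy]phenyl}tetrahydro-1H,3H-furo[3,4-c]furan | COc1cc([C@H]2OC[C@@H]3[C@H]2CO[C@H]3c2ccc(OCC=C(C)C)c(OC)c2)ccc1O[Si](C(C)C)(C(C)C)C(C)C | intermediate
24 | 2-methoxy-4-[(1S,3aS,4R,6aS)-4-{3-methoxy-4-[(3-methylbut-2-en-1-yl)oxy]phenyl}tetrahydro-1H,3H-furo[3,4-c]furan-1-yl]phenol | COc1cc([C@H]2OC[C@@H]3[C@H]2CO[C@H]3c2ccc(OCC=C(C)C)c(OC)c2)ccc1O | target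

**Step count and risks**
Total step count: 13. Longest linear sequence: 11 steps (steps 1, 2, 5, 6, 7, 8, 9, 10, 11, 12, 13, from compound 1); steps 3 and 4 form the side branch.

Steps most likely to fail:

Step 7. The carbene may add to the vinyl group with poor facial selectivity, placing the C7' aryl group syn instead of anti to the cyclopropane CH2. The carbenoid may also attack the electron-rich benzylic arene, or the catalyst may ionise the allylic ester and transpose it before carbene transfer. The fallback sets out from 12 and comes back at 16, and forms the same C8–C8' bond by a radical ring closure. Iodination of 12 with N-iodosuccinimide in MeCN should give the 2-iodo-3-oxopropanoate F1. Iodine-atom-transfer radical cyclisation (dilauroyl peroxide, benzene, 80 °C; 5-exo closure onto the internal alkene carbon, the allylic aryl group directing the new CH2I group trans) should give the iodomethyl lactone F2. K2CO3 in MeCN at 60 °C should then close ring A by O-alkylation of the aroyl enolate, directly or through 15 and the iodide released, to give 16.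

Step 8. Hydrogen uptake by the tetrasubstituted, donor- and acceptor-substituted double bond may be too slow on the pyridine-moderated catalyst, and without the moderator hydrogenolysis of the benzylic lactone C–O bond and of the benzyl ether would take over. The fallback sets out from 16 and comes back at 17 by ionic hydrogenation (Et3SiH, CF3CO2H, CH2Cl2, −20 °C). Protonation at C8 from the convex face gives the cis-fused 2-aryl oxocarbenium ion, and hydride is then delivered to C7 from the same convex face, so the aryl group again ends up endo. This fallback makes no new compound (F0).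

Step 5. The ester enolate may be acylated incompletely or twice, and proton exchange between enolate and product may stall the condensation. The fallback sets out from 5 and comes back at 12 by an aldol–oxidation sequence. The lithium enolate of 5 (LiN(i-Pr)2, THF, −78 °C) is added to 3-methoxy-4-(triisopropylsilyloxy)benzaldehyde F3, made from vanillin with i-Pr3SiCl and imidazole. This should give the β-hydroxy ester F4 as a mixture of carbinol epimers, which does not matter. Oxidation of F4 with Dess–Martin periodinane in CH2Cl2 should give 12.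

**Further compounds**
F1 | step 7 | (R)-1-[4-(benzyloxy)-3-methoxyphenyl]prop-2-en-1-yl 2-iodo-3-[3-methoxy-4-(triisopropylsilyloxy)phenyl]-3-oxopropanoate | COc1cc(C(=O)C(I)C(=O)O[C@H](C=C)c2ccc(OCc3ccccc3)c(OC)c2)ccc1O[Si](C(C)C)(C(C)C)C(C)C
F2 | step 7 | (4R,5R)-5-[4-(benzyloxy)-3-methoxyphenyl]-4-(iodomethyl)-3-[3-methoxy-4-(triisopropylsilyloxy)benzoyl]dihydrofuran-2(3H)-one (aryl and CH2I trans) | COc1cc(C(=O)C2C(=O)O[C@@H](c3ccc(OCc4ccccc4)c(OC)c3)[C@@H]2CI)ccc1O[Si](C(C)C)(C(C)C)C(C)C
F0 | step 8 | none | none
F3 | step 5 | 3-methoxy-4-(triisopropylsilyloxy)benzaldehyde | COc1cc(C=O)ccc1O[Si](C(C)C)(C(C)C)C(C)C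
F4 | step 5 | (R)-1-[4-(benzyloxy)-3-methoxyphenyl]prop-2-en-1-yl 3-hydroxy-3-[3-methoxy-4-(triisopropylsilyloxy)phenyl]propanoate | COc1cc(C(O)CC(=O)O[C@H](C=C)c2ccc(OCc3ccccc3)c(OC)c2)ccc1O[Si](C(C)C)(C(C)C)C(C)C
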